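**Assumptions (one line):** The L-sorbose-derived (ent-Shi) ketone is taken to give the (6S,7S) trans-epoxide, by analogy with the D-ketone giving (R,R)-trans-β-methylstyrene oxide. The C10 configuration of early intermediates is not controlled. It is erased by oxidation in Step 6 and set again in Step 7.

## Retrosynthesis

1. The target comes from the C2-symmetric bis-ketone by (S)-CBS mono-reduction, which sets the single C10 (R) carbinol.
2. The bis-ketone comes from the diol by oxidation. The diol comes from Ni(0) homocoupling of one allylic bromide, which forms the central CH2–CH2 bond.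
3. The monomer is a trans-fused cyclohexene/oxepane. It comes from a 6,7:10,11-diepoxyfarnesyl acetate in one cascade. The cyclohexene forms first, by epoxide-initiated cation–olefin closure of C2 onto C7. The oxepane forms second, by 7-endo opening of the terminal epoxide by C6–O.
4. The diepoxide comes from Shi asymmetric epoxidation of commercial farnesyl acetate, which sets C6 and C7.

## Route

**Step 1**
Reactants: 1 (2E,6E)-farnesyl acetate; 2 ent-Shi ketone (catalyst)
Product: 3 (2E,6S,7S)-6,7:10,11-diepoxyfarnesyl acetate (C10 configuration unspecified)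
Conditions: ketone 2 (0.6 equiv), Oxone (4 equiv), K2CO3, Bu4NHSO4, MeCN/DMM/aq. Na2B4O7–EDTA buffer (pH 10.5), 0 °C
Reagents that add atoms: Oxone, the O-atom source (OOS(=O)(=O)[O-].[K+])
Why: Shi asymmetric epoxidation (chiral dioxirane, spiro transition state) epoxidises the two most electron-rich, unhindered trisubstituted alkenes (6,7 and 10,11). The 2,3-alkene is deactivated by the allylic acetate. The E-alkene gives the trans-(6S,7S) epoxide, which fixes C6 and C7.

**Step 2**
Reactants: 3
Product: 4 [(5aS,9aS)-3-hydroxy-2,2,5a,7-tetramethyl-2,3,4,5,5a,8,9,9a-octahydro-1-benzoxepin-6-yl]methyl acetate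
Conditions: BF3·OEt2 (2 equiv), CH2Cl2, –78 → –20 °C; then sat. aq. NaHCO3
Reagents that add atoms: none
Why: This is an epoxide-initiated cation–olefin cyclization.
- The Lewis-acid-opened 6,7-epoxide is attacked by C2 of the C2=C3 alkene at C7. Attack is anti to the C–O bond, through a chair transition state.
- This gives the trans-fused geometry: axial Me and H, equatorial C6–O and C8.
- C6 is retained and C7 is set by inversion. Loss of H from C2 gives the tetrasubstituted Δ2,3 alkene.
- The C6–O then opens the terminal epoxide at the tertiary C11 (7-endo), which forms the oxepane. C10 keeps its configuration.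

**Step 3**
Reactants: 4
Product: 5 (5aS,9aS)-6-(hydroxymethyl)-2,2,5a,7-tetramethyl-octahydro-1-benzoxepin-3-ol
Conditions: K2CO3, MeOH, 25 °C
Reagents that add atoms: none
Why: Base methanolysis of the primary acetate (transesterification) leaves the hindered secondary alcohol, ether and alkene untouched, and no stereocenter is involved.

**Step 4**
Reactants: 5
Product: 6 (5aS,9aS)-6-(bromomethyl)-2,2,5a,7-tetramethyl-octahydro-1-benzoxepin-3-ol
Conditions: PPh3, CBr4, CH2Cl2, 0 °C, 30 min
Reagents that add atoms: CBr4 (BrC(Br)(Br)Br)
Why: Appel bromination is selective for the unhindered primary allylic OH over the neopentyl-type secondary OH, and it proceeds without allylic transposition.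

**Step 5**
Reactants: 6 (2 equiv)
Product: 7 diol dimer, 1,2-bis[(5aS,9aS)-3-hydroxy-2,2,5a,7-tetramethyl-octahydro-1-benzoxepin-6-yl]ethane
Conditions: Ni(cod)2 (1.2 equiv), DMF, 25 °C
Reagents that add atoms: none
Why: Ni(0) reductive homocoupling of allylic bromides goes through a bis(π-allyl)nickel species and couples at the unhindered primary termini. This forms the CH2–CH2 linker and keeps the tetrasubstituted alkenes in place.

**Step 6**
Reactants: 7
Product: 8 bis-ketone, 1,2-bis[(5aS,9aS)-2,2,5a,7-tetramethyl-3-oxo-octahydro-1-benzoxepin-6-yl]ethane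
Conditions: Dess–Martin periodinane (3 equiv), NaHCO3, CH2Cl2, 25 °C
Reagents that add atoms: none
Why: Dess–Martin oxidation is mild and neutral, so the tetrasubstituted alkenes and tertiary ethers survive. It also removes the uncontrolled C10 centers, giving one C2-symmetric compound.

**Step 7**
Reactants: 8; (S)-Me-CBS 9 (catalyst)
Product: 10 target
Conditions: 9 (0.3 equiv), catecholborane (0.8 equiv), toluene, –78 °C; recycle recovered 8
Reagents that add atoms: none (only hydride, which becomes H)
Why: CBS reduction is catalyst-controlled.
- The quaternary C11 acts as the large group and C9 as the small one.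
- (S)-CBS delivers hydride to give the (R)-carbinol at C10, matching the target.
- Substoichiometric borane gives mono-reduction of the symmetric bis-ketone, statistically.

## Compound list

| # | Name | SMILES | Role |
|---|---|---|---|
| 1 | (2E,6E)-farnesyl acetate | CC(C)=CCC/C(C)=C/CC/C(C)=C/COC(C)=O | starting material |
| 2 | ent-Shi ketone (1,2:4,5-di-O-isopropylidene-β-L-erythro-2,3-hexodiulo-2,6-pyranose); purchased, or 2 steps from L-sorbose | C1[C@@H]2OC(C)(C)O[C@@H]2C(=O)[C@@]3(O1)COC(C)(C)O3 | starting material (catalyst) |
| 3 | (2E,6S,7S)-6,7:10,11-diepoxyfarnesyl acetate | CC(=O)OC/C=C(\C)CC[C@@H]1O[C@@]1(C)CCC1OC1(C)C | intermediate |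
| 4 | benzoxepine acetate (trans-fused 6/7 oxepan-3-ol, 5aS,9aS) | CC1=C(COC(C)=O)[C@]2(C)CCC(O)C(C)(C)O[C@H]2CC1 | intermediate |
| 5 | allylic alcohol diol (5aS,9aS) | CC1=C(CO)[C@]2(C)CCC(O)C(C)(C)O[C@H]2CC1 | intermediate |
| 6 | allylic bromide (5aS,9aS) | CC1=C(CBr)[C@]2(C)CCC(O)C(C)(C)O[C@H]2CC1 | intermediate |
| 7 | diol dimer | CC1=C(CCC2=C(C)CC[C@@H]3OC(C)(C)C(O)CC[C@@]23C)[C@]2(C)CCC(O)C(C)(C)O[C@H]2CC1 | intermediate |
| 8 | C2-symmetric bis-ketone | CC1=C(CCC2=C(C)CC[C@@H]3OC(C)(C)C(=O)CC[C@@]23C)[C@]2(C)CCC(=O)C(C)(C)O[C@H]2CC1 | intermediate |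
| 9 | (S)-Me-CBS | CB1OC(c2ccccc2)(c2ccccc2)[C@@H]2CCCN12 | starting material (catalyst) |
| 10 | target | CC1=C(CCC2=C(C)CC[C@@H]3OC(C)(C)[C@H](O)CC[C@@]23C)[C@]2(C)CCC(=O)C(C)(C)O[C@H]2CC1 | target |

In compounds 3–7 the C10 configuration is left unspecified.

**Total steps:** 7 (2 is a purchased catalyst, or 2 steps from L-sorbose, not counted).
**Longest linear sequence:** 7 steps, from 1 to 10. Step 5 joins two copies of the same intermediate.

## Three steps most likely to fail

1. **Step 2, the two-ring cascade.**
   - Risks: 6-exo closure to a tetrahydropyran instead of the 7-endo oxepane; wrong alkene isomer; competing attack by the epoxide oxygen.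
   - Fallback (different approach): mask the terminal alkene as a bromohydrin. Shi-epoxidise 6,7 only, cyclise the cyclohexene alone, then form the oxepane separately. Do this by isomerising the terminal epoxide to the C10 allylic alcohol with C11=CH2, then Co-catalysed Markovnikov HAT hydroalkoxylation by C6–OH, then oxidising C10.
2. **Step 5, Ni homocoupling.**
   - Risk: a hindered allylic bromide may couple at C3 (the γ position) or decompose.
   - Fallback: Biellmann-type sulfone coupling. Convert half of 6 to its allylic phenyl sulfone, alkylate the sulfone anion with 6 (OH protected as TBS ether), then remove the sulfone with Pd/LiBHEt3.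
3. **Step 7, mono-CBS reduction.**
   - Risk: the yield is capped near 50% by statistics, and facial selectivity on a cyclic ketone may be poor.
   - Fallback: make the two halves different before coupling. Prepare the (10R)-TBS-alcohol monomer by CBS reduction of the monomeric ketone, and couple it unsymmetrically with the ketone monomer through the sulfone route above.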